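The easy step came first, and it was a count: I took each event as one electrophile meeting one nucleophile to give one target and one acid set free, and I asked what became of that acid.

common to all: nucleophile 0.846 M
- ash: electrophile 0.94 M; the very flask that is asked about, followed so far
- larch: electrophile 0.63 M; run made earlier
- flask: electrophile 0.94 M; time 8.0 d

| ash: time / d | ash: target / % | larch: time / h | larch: target / % |
|---|---|---|---|
| 0.417 | 23.5 | 4.00 | 13.8 |
| 0.625 | 28.0 | 8.00 | 23.2 |
| 1.04 | 31.6 | 12.0 | 29.5 |
| 1.67 | 31.9 | 15.0 | 33.0 |
| 3.00 | 27.9 | 20.0 | 37.8 |
| 5.00 | 22.2 | 25.0 | 40.3 |

(each reading ± 0.3 percentage points)

- autumn: at 8.0 d add electrophile, 50.0% of the amount charged, then wait 8.0 d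
- dawn: change nothing and wait 8.0 d more
- dusk: at 8.0 d take out 90% of the acid set free then present, then wait 8.0 d

- additions leave the volume as it is
- the analysis behind the earlier runs scatters by 0.3 percentage points, standard deviation

- target, in percent of the electrophile first charged, at 8.0 d
- which option adds most target ("none" when 2 percentage points or less is all one gets) (autumn / dawn / dusk / none)
- target present, in percent of the electrophile first charged, after autumn
- target present, in percent of the electrophile first charged, after dusk

If the acid did nothing, the flask was plain second order with the nucleophile as limiting reagent, and the target could climb to 90.0% of the electrophile charged. If each acid at once bound a second nucleophile, every event cost two nucleophiles, and I named the result the salt ceiling C, the nucleophile charge over twice the electrophile charge, which counts the events of electrophile with nucleophile as a share of the electrophile charged, and so the target that version can make, but not any electrophile that goes another way: 45.0%, half of the first figure. Larch gave the clock: 13.8% reacted in 4.00 h, at the nucleophile charge of the flask, which is a time constant τ of about 1.21 d, so at that opening pace C came within about 0.544 d. The ash run stood near the second version, since its rise bent over at about a day and it then fell from 31.9% at 1.67 d to 22.2% at 5.00 d, a loss of 0.109 d⁻¹, with its peak below C. By my rule, acid taken out lifts C by half its amount over the electrophile charge, so the lift from dusk went with the amount of acid standing free.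

The forecast gave 16.5% at 8.0 d, 4% after autumn and 22% after dusk, with dusk as best, on the ground that “Removing the acid frees nucleophile, which converts the remaining electrophile (about 0.1 M) mostly to target”.

The flask gave 16.8%, then 6.39% after autumn and 11.7% after dusk, a change of −5.1 percentage points for dusk, so the best choice was none.

    nucleophile + acid set free ⇌ protonated nucleophile, settled at all times (K = 4400 M⁻¹)
    electrophile + target → side product (k = 1.80 × 10⁻⁴ M⁻¹ min⁻¹)
    electrophile + nucleophile → acid set free + target (k = 8.50 × 10⁻⁴ M⁻¹ min⁻¹)
    target ⇌ isomer of the product (K = 0.500, k = 5.50 × 10⁻⁵ min⁻¹)

The consumption of nucleophile is the main reason for the low target: the run without it reached 60.2% against 16.8%. In the flask, target, isomer of the product and half the side product, which counts two, sum to 46.0%, against C of 45.0%. Dusk removed 90% of 0.0236 M free acid beside 0.409 M protonated nucleophile, lifting C by 1.1 points. The neighbour charged with 1.4 M of nucleophile has C of 74.5%, and its sum came to 73.4%, of which target was 39.5%.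

The runs come from a simulation for an exercise; noise was put on by code.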